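**The clock.** Turn the west run into one time before reckoning the flask: it was charged with 2 M of partner, as the flask is.

| flask | starting material | partner | remark | time |
|---|---|---|---|---|
| east | 0.80 M | 1 M | run made earlier |  |
| north-west | 0.80 M | 1.5 M | run made earlier |  |
| west | 0.40 M | 2 M | run made earlier |  |
| flask | 0.80 M | 2.00 M |  | 6.0 h |

| run | time / h | over-reaction product / % | target / % |
|---|---|---|---|
| east | 0.500 | 1 | 1 |
| east | 1.00 | 1 | 6 |
| east | 1.50 | 0 | 11 |
| east | 2.00 | 6 | 13 |
| east | 2.50 | 6 | 16 |
| east | 3.00 | 6 | 15 |
| east | 4.00 | 12 | 17 |
| north-west | 0.500 | 0 | 5 |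
| north-west | 1.00 | 1 | 12 |
| north-west | 1.50 | 9 | 15 |
| north-west | 2.00 | 11 | 21 |
| north-west | 2.50 | 12 | 20 |
| north-west | 3.00 | 17 | 21 |
| north-west | 4.00 | 20 | 25 |
| west | 0.250 | 0 | 5 |
| west | 0.500 | 2 | 10 |
| west | 1.00 | 6 | 17 |
| west | 2.00 | 23 | 26 |
| west | 4.00 | 48 | 21 |

(readings scatter by 1.5 percentage points)

- ratio of over-reaction product to target at 8.0 min
- ratio of over-reaction product to target at 1.0 h
- ratio of over-reaction product to target at 6.0 h
- which of over-reaction product and target there is more of at 6.0 h

- the earlier runs were read with a standard deviation of 1.5 percentage points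

**Target lifetime.** Up to 2.00 h the west run gives 1.34 h. This reading is the target lifetime: the time-integral of target divided by the over-reaction product formed by then, a pseudo-first-order time. We take it to lengthen as [partner] falls, in inverse proportion.

**First instants.** In the flask over-reaction product grows from target. If target grows in step with time, as the west run's first readings of 5% and 10% suggest, their ratio is time over twice the lifetime; if it grows as the square of time, as the east run's 1% and 6% suggest, it is time over 3 lifetimes. At 8.0 min we reckon 0.0332 to 0.0498.

**The middle.** At 1.0 h the same two lines give the flask 0.249 to 0.373, while target is still building.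

**The end.** Stretched to 6.0 h, the lines give the flask 1.49 to 2.24. This is crude, since falling [partner] lowers the ratio and a fading supply of target raises it. Still, 6.0 h lies beyond 3 lifetimes, 4.02 h, so we expect over-reaction product to lead.

**The forecast.** The forecast gives 0.045, 0.37 and 3.7, the last above both our crude figures, with over-reaction product ahead. One of its grounds reads: “In the flask, partner falls from 2 to about 1.05 M by 6 h.”

**The flask.** The ratios come out at 0.0399, 0.343 and 2.11, with over-reaction product ahead at 46.6% against 22.1%.

    starting material + partner → intermediate A (k = 0.00879 M⁻¹ min⁻¹)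
    starting material ⇌ intermediate B (K = 1.10, k = 0.0300 min⁻¹)
    partner + target → over-reaction product (k = 0.00725 M⁻¹ min⁻¹)
    partner + intermediate A → target (k = 0.0141 M⁻¹ min⁻¹)

**Lifetime again.** At 6.00 h the flask holds 0.459 M of partner, so our west-run reading, scaled in inverse proportion to [partner], estimates the target lifetime at 5.83 h, with the scatter of those readings in it. That estimate is longer than the 2.58 h lifetime of intermediate A on its way to target, of which 8.64% still stands. In the neighbouring flask charged with 1.2 M of partner, 17.9% of that charge is left at 6.00 h, the same reckoning gives a lifetime of 12.4 h, and the ratio stands at 0.842.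

The runs come from a simulation for an exercise, noise included.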